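The constants are made up; what happens was integrated by code.

Count the reagent.

substrate 0.50 mM (fed, over 6.0 s); reagent 0.400 mM; time 2.5 min

1. at 2.5 min, what has stopped the reaction, if anything has (it is still moving / forward and back rates have come level / the reagent has run out first / all of the substrate has reacted)
2. share of the substrate used up at 2.5 min
3. target at 2.5 min, in percent of the substrate charged

- for target the crystals are counted in
- as a solid, counted per litre of solution: crystals
- the reaction counts as stopped when no species that holds the substrate changes by six tenths of a point or more over the second half of the time
- run time (flask): 2.5 min

We keep the books on the reagent, the limiting reagent here, since 0.400 mM stands against 0.50 mM of substrate. Each unit that leaves takes one unit of substrate with it, into target or its isomer, so the free substrate stays 0.100 mM above the free reagent. Both reactions run back, and target has a solubility of 0.0073 mM. The charges multiply to 0.200 mM^2, far above the solubility of target divided by its equilibrium constant, so we expect crystals to form. While they last, we expect [substrate][reagent] to come to rest at the pair ceiling, the solubility of target divided by its equilibrium constant of 2100 M⁻¹: 0.00348 mM^2.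

Our zero is the symmetric case: with equal charges, each free amount would be 0.0590 mM. The excess tilts this, and solving the product with that offset gives the first entry, 0.0273 mM of free reagent. The isomer, with its constant of 5800 M⁻¹, takes 0.0202 mM. Solution holds 0.0073 mM of dissolved target, and the crystals take the remaining 0.345 mM. At that free reagent the forward half-life of substrate by the isomer step is 35.8 s, short against 2.5 min. So we commit to level rates, a conversion of 74.5% and target at 70.5%.

The forecast gives forward and back rates have come level, 74.5% and 70.5%, on the ground that “Crystallisation pins dissolved target at its solubility”.

The flask gives forward and back rates have come level, 74.5% and 70.5%. Its free amounts at 2.50 min multiply to 0.00348 mM^2, against the ceiling of 0.00348 mM^2.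

    substrate + reagent ⇌ isomer of the product (K1 = 5800 M⁻¹, k1 = 710 M⁻¹ s⁻¹)
    crystals ⇌ target, rate k2*(cs2 - [target]) while solid is left; crystals form when [target] > cs2 (cs2 = 0.0073 mM, k2 = 3.1 s⁻¹)
    substrate + reagent ⇌ target (K3 = 2100 M⁻¹, k3 = 1200 M⁻¹ s⁻¹)

The main reason this flask stops short of full conversion is the depletion of reagent: with that depletion taken away, the flask reaches 98.3% instead of 74.5%, which accounts for 93% of what is missing, and that is a change that would turn the forecast wrong. The ceiling stays in the neighbour flask with 0.16 mM of reagent, where the offset becomes 0.340 mM. This gives 0.00993 mM of free reagent and 26.0% of target. That neighbour flask holds 26.0% of target.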